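**Retrosynthetic overview**
1. The last operations are global desilylation and, before it, a Suzuki coupling that forms the vinyl–butenolide bond from an α-bromobutenolide and an epoxy-vinylboronate.
2. The key disconnection is the butenolide O1–C5 bond. A carboxylate held cis to an alkyne closes 5-exo-dig on a 2-bromo-2-en-4-ynoic acid, which is made in the same flask from a terminal polyenyne and (E)-2,3-dibromoacrylic acid.
3. The polyenyne comes from a symmetric C14 tetraenediyne (twofold Wittig of a C6 enynyl phosphonium salt on a glyoxal equivalent), coupled once (Sonogashira) with a ring enol triflate.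
4. The oxirane C–O bonds come from Sharpless epoxidation of the allylic alcohol made from the same enol triflate, followed by oxidation and boron–Wittig olefination.
5. Ring order: both six-membered rings come intact from (−)-actinol through one common triflate. The oxirane is formed first (step 4) and the butenolide last (step 11).

Assumption: the target is (3S,5R,6S,3'R)-pyrrhoxanthinol as drawn. (−)-Actinol, the industrial zeaxanthin intermediate, is taken as a purchasable chiral-pool material.

**Step 1**
Reactants: 1 (−)-actinol, (4R,6R)-4-hydroxy-2,2,6-trimethylcyclohexan-1-one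
Product: 2 (4R,6R)-4-[(tert-butyldimethylsilyl)oxy]-2,2,6-trimethylcyclohexan-1-one
Conditions: TBSCl, imidazole, DMF, rt
Reagents that add atoms: tert-butyldimethylsilyl chloride CC(C)(C)[Si](C)(C)Cl
Why: Imidazole-promoted silyl ether formation masks the only acidic proton before the strong-base step and touches no stereocentre.

**Step 2**
Reactants: 2 TBS-actinol
Product: 4 (R)-4-[(tert-butyldimethylsilyl)oxy]-2,6,6-trimethylcyclohex-1-en-1-yl trifluoromethanesulfonate, via lithium enolate 3 (not isolated)
Conditions: LiN(iPr)2, THF, −78 °C; PhNTf2, −78 °C → rt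
Reagents that add atoms: N-phenylbis(trifluoromethanesulfonimide) O=S(=O)(C(F)(F)F)N(c1ccccc1)S(=O)(=O)C(F)(F)F
Why: Only C6 carries an α-hydrogen, so one enolate forms, and its O-sulfonylation (enol triflate synthesis) erases the C6 centre, keeps the carbinol centre R and gives the single electrophile used for both rings.

**Step 3**
Reactants: 4 enol triflate; 5 (tributylstannyl)methanol
Product: 6 {(R)-4-[(tert-butyldimethylsilyl)oxy]-2,6,6-trimethylcyclohex-1-en-1-yl}methanol
Conditions: Pd(PPh3)4 (10 mol %), LiCl, 1,4-dioxane, 100 °C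
Reagents that add atoms: none
Why: Stille hydroxymethylation, in which chloride-assisted oxidative addition of the vinyl triflate and preferential transfer of the CH2OH group from tin give the allylic alcohol in one step.

**Step 4**
Reactants: 6 allylic alcohol
Product: 7 {(1R,4S,6R)-4-[(tert-butyldimethylsilyl)oxy]-2,2,6-trimethyl-7-oxabicyclo[4.1.0]heptan-1-yl}methanol (oxirane anti to the silyloxy group)
Conditions: Ti(OiPr)4 (0.3 equiv), D-(−)-diethyl tartrate (0.36 equiv), t-BuOOH, 4 Å MS, CH2Cl2, −20 °C
Reagents that add atoms: tert-butyl hydroperoxide CC(C)(C)OO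
Why: Sharpless asymmetric epoxidation, in which the allylic hydroxyl binds the catalyst formed from Ti(OiPr)4 and D-(−)-diethyl tartrate and oxygen is delivered under reagent control to the face anti to the silyloxy group, setting both quaternary C–O centres (5R,6R in carotenoid numbering).

**Step 5**
Reactants: 7 epoxy alcohol
Product: 8 (1S,4S,6R)-4-[(tert-butyldimethylsilyl)oxy]-2,2,6-trimethyl-7-oxabicyclo[4.1.0]heptane-1-carbaldehyde
Conditions: (n-Pr)4N[RuO4] (5 mol %), NMO, 4 Å MS, CH2Cl2, rt
Reagents that add atoms: none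
Why: Ley–Griffith oxidation is neutral, so the oxirane and silyl ether survive, and the aldehyde has no α-hydrogen and cannot epimerise.

**Step 6**
Reactants: 8 epoxy aldehyde; 9 bis(4,4,5,5-tetramethyl-1,3,2-dioxaborolan-2-yl)methane
Product: 11 2-[(E)-2-{(1S,4S,6R)-4-[(tert-butyldimethylsilyl)oxy]-2,2,6-trimethyl-7-oxabicyclo[4.1.0]heptan-1-yl}ethenyl]-4,4,5,5-tetramethyl-1,3,2-dioxaborolane, via lithiated diboronate 10 (not isolated)
Conditions: 2,2,6,6-tetramethylpiperidine, n-BuLi, THF, 0 °C; 9; then 8, −78 °C → rt
Reagents that add atoms: none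
Why: Boron–Wittig olefination, in which the gem-diboryl carbanion adds to the non-enolisable aldehyde and syn B–O elimination from the less crowded adduct gives the E-alkenylboronate without touching the three ring stereocentres.

**Step 7**
Reactants: 12 (E)-3-methylpent-2-en-4-yn-1-ol
Product: 14 tributyl[(E)-3-methylpent-2-en-4-yn-1-yl]phosphonium bromide, via allylic bromide 13 (not isolated)
Conditions: PBr3, Et2O, 0 °C; then PBu3, toluene, rt
Reagents that add atoms: phosphorus tribromide BrP(Br)Br; tributylphosphine CCCCP(CCCC)CCCC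
Why: SN2 bromination of the primary allylic alcohol followed by quaternisation of the phosphine (phosphonium salt synthesis) leaves the E-enyne geometry untouched.

**Step 8**
Reactants: 14 phosphonium bromide (2.1 equiv); 15 1,4-dioxane-2,3-diol
Product: 19 (3E,5E,7E,9E)-3,10-dimethyldodeca-3,5,7,9-tetraene-1,11-diyne, via ylide 16 (not isolated), via glyoxal 17 (not isolated), via dienynal 18 (not isolated)
Conditions: NaOMe, CH2Cl2, 0 °C; then 15, 0 °C → rt, dark; crystallise
Reagents that add atoms: none
Why: Twofold Wittig olefination, in which 15 releases anhydrous glyoxal and allylic tributylphosphonium ylides give E-alkenes, so both new disubstituted double bonds are E while the trisubstituted E-bonds are carried in from 12.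

**Step 9**
Reactants: 4 enol triflate; 19 tetraenediyne (3 equiv)
Product: 20 (R)-tert-butyl({4-[(3E,5E,7E,9E)-3,10-dimethyldodeca-3,5,7,9-tetraene-1,11-diyn-1-yl]-3,5,5-trimethylcyclohex-3-en-1-yl}oxy)dimethylsilane
Conditions: Pd(PPh3)4 (5 mol %), CuI (10 mol %), iPr2NH, DMF, rt → 40 °C, dark
Reagents that add atoms: none
Why: Sonogashira coupling of the hindered enol triflate, in which the threefold excess of the cheap symmetric diyne keeps double coupling low and the surplus is recovered by chromatography.

**Step 10**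
Reactants: 21 propiolic acid
Product: 22 (E)-2,3-dibromoprop-2-enoic acid
Conditions: Br2, LiBr, AcOH, rt, dark; recrystallise
Reagents that add atoms: bromine BrBr
Why: Bromide-assisted electrophilic anti-addition of bromine to the alkyne gives the E-dibromide, in which the β-bromine is cis to the carboxyl group as the ring closure requires.

**Step 11 (key step)**
Reactants: 20 terminal polyenyne; 22 (E)-2,3-dibromoacrylic acid (1.3 equiv)
Product: 24 (5Z)-3-bromo-5-[(2E,4E,6E,8E)-11-{(4R)-4-[(tert-butyldimethylsilyl)oxy]-2,6,6-trimethylcyclohex-1-en-1-yl}-2,9-dimethylundeca-2,4,6,8-tetraen-10-yn-1-ylidene]furan-2(5H)-one, via bromoenynoic acid 23 (not isolated)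
Conditions: Pd(PPh3)4 (5 mol %), CuI (10 mol %), Et3N (3 equiv), BHT, MeCN–THF, 0 °C → rt, dark, argon
Reagents that add atoms: none
Why: Proposed new method: the free dibromo acid serves as a three-point linchpin in a coupling–lactonisation cascade on a polyenyne, which has not been shown; zerovalent palladium should insert only into the β-C–Br bond (a vinylogous acyl bromide assisted by the cis carboxylate, whereas the α-C–Br bond is cross-conjugated and shielded by the carboxylate, and the E-geometry disfavours both anti-dehydrobromination and decarboxylative loss of bromide), the acetylide made from 20 with CuI transfers with retention to give 23, whose carboxylate adds anti and 5-exo-dig to the neighbouring alkyne activated by divalent palladium or monovalent copper, and protonolysis by Et3NH+ leaves O and chain on the same side (the Z-ylidene C–O bond), while the ring-conjugated internal alkyne has no tethered nucleophile and the α-bromide of 24 survives because 20 is the limiting partner; closest known reaction type: tandem Sonogashira coupling/5-exo-dig lactonisation of (Z)-3-halopropenoic acids and silver-catalysed lactonisation of isolated 2-bromo-2-en-4-ynoic acids.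

**Step 12**
Reactants: 24 bromobutenolide; 11 alkenylboronate (1.2 equiv)
Product: 25 bis(tert-butyldimethylsilyl) ether of the target (both ring hydroxyls silylated)
Conditions: Pd(OAc)2 (5 mol %), SPhos (10 mol %), K3PO4, THF–H2O (10:1), 30 °C, dark
Reagents that add atoms: none
Why: Suzuki–Miyaura coupling proceeds with retention at both sp2 carbons, α-bromobutenolides undergo oxidative addition readily, and phosphate base at 30 °C spares the lactone, the hindered vinyl oxirane and the polyene.

**Step 13**
Reactants: 25 bis-silyl ether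
Product: 26 (3S,5R,6S,3'R)-pyrrhoxanthinol, the target
Conditions: Bu4NF, AcOH (1:1), THF, 0 °C → rt, dark
Reagents that add atoms: none
Why: Buffered fluoride desilylation is close to neutral, so the acid-labile oxirane and the base-labile ylidenebutenolide survive and no stereocentre or double bond is touched.

**Compound list**
1 | (−)-actinol, (4R,6R)-4-hydroxy-2,2,6-trimethylcyclohexan-1-one | C[C@H]1C(=O)C(C)(C)C[C@H](O)C1 | starting material
2 | (4R,6R)-4-[(tert-butyldimethylsilyl)oxy]-2,2,6-trimethylcyclohexan-1-one | C[C@H]1C(=O)C(C)(C)C[C@H](O[Si](C)(C)C(C)(C)C)C1 | intermediate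
3 | lithium (R)-4-[(tert-butyldimethylsilyl)oxy]-2,6,6-trimethylcyclohex-1-en-1-olate | CC1=C([O-])C(C)(C)C[C@H](O[Si](C)(C)C(C)(C)C)C1.[Li+] | intermediate
4 | (R)-4-[(tert-butyldimethylsilyl)oxy]-2,6,6-trimethylcyclohex-1-en-1-yl trifluoromethanesulfonate | CC1=C(OS(=O)(=O)C(F)(F)F)C(C)(C)C[C@H](O[Si](C)(C)C(C)(C)C)C1 | intermediate
5 | (tributylstannyl)methanol | CCCC[Sn](CCCC)(CCCC)CO | starting material
6 | {(R)-4-[(tert-butyldimethylsilyl)oxy]-2,6,6-trimethylcyclohex-1-en-1-yl}methanol | CC1=C(CO)C(C)(C)C[C@H](O[Si](C)(C)C(C)(C)C)C1 | intermediate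
7 | {(1R,4S,6R)-4-[(tert-butyldimethylsilyl)oxy]-2,2,6-trimethyl-7-oxabicyclo[4.1.0]heptan-1-yl}methanol | OC[C@@]12O[C@]1(C)C[C@@H](O[Si](C)(C)C(C)(C)C)CC2(C)C | intermediate
8 | (1S,4S,6R)-4-[(tert-butyldimethylsilyl)oxy]-2,2,6-trimethyl-7-oxabicyclo[4.1.0]heptane-1-carbaldehyde | O=C[C@@]12O[C@]1(C)C[C@@H](O[Si](C)(C)C(C)(C)C)CC2(C)C | intermediate
9 | bis(4,4,5,5-tetramethyl-1,3,2-dioxaborolan-2-yl)methane | CC1(C)OB(CB2OC(C)(C)C(C)(C)O2)OC1(C)C | starting material
10 | lithio-bis(4,4,5,5-tetramethyl-1,3,2-dioxaborolan-2-yl)methane | [Li]C(B1OC(C)(C)C(C)(C)O1)B1OC(C)(C)C(C)(C)O1 | intermediate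
11 | 2-[(E)-2-{(1S,4S,6R)-4-[(tert-butyldimethylsilyl)oxy]-2,2,6-trimethyl-7-oxabicyclo[4.1.0]heptan-1-yl}ethenyl]-4,4,5,5-tetramethyl-1,3,2-dioxaborolane | CC1(C)OB(/C=C/[C@@]23O[C@]2(C)C[C@@H](O[Si](C)(C)C(C)(C)C)CC3(C)C)OC1(C)C | intermediate
12 | (E)-3-methylpent-2-en-4-yn-1-ol | C#C/C(C)=C/CO | starting material
13 | (E)-5-bromo-3-methylpent-3-en-1-yne | C#C/C(C)=C/CBr | intermediate
14 | tributyl[(E)-3-methylpent-2-en-4-yn-1-yl]phosphonium bromide | C#C/C(C)=C/C[P+](CCCC)(CCCC)CCCC.[Br-] | intermediate
15 | 1,4-dioxane-2,3-diol | OC1OCCOC1O | starting material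
16 | tributyl[(E)-3-methylpent-2-en-4-yn-1-ylidene]phosphorane | C#C/C(C)=C/C=P(CCCC)(CCCC)CCCC | intermediate
17 | glyoxal | O=CC=O | intermediate
18 | (2E,4E)-5-methylhepta-2,4-dien-6-ynal | C#C/C(C)=C/C=C/C=O | intermediate
19 | (3E,5E,7E,9E)-3,10-dimethyldodeca-3,5,7,9-tetraene-1,11-diyne | C#C/C(C)=C/C=C/C=C/C=C(C)/C#C | intermediate
20 | (R)-tert-butyl({4-[(3E,5E,7E,9E)-3,10-dimethyldodeca-3,5,7,9-tetraene-1,11-diyn-1-yl]-3,5,5-trimethylcyclohex-3-en-1-yl}oxy)dimethylsilane | CC1=C(C#C/C(C)=C/C=C/C=C/C=C(C)/C#C)C(C)(C)C[C@H](O[Si](C)(C)C(C)(C)C)C1 | intermediate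
21 | propiolic acid | C#CC(=O)O | starting material
22 | (E)-2,3-dibromoprop-2-enoic acid | OC(=O)/C(Br)=C\Br | intermediate
23 | (2E,6E,8E,10E,12E)-2-bromo-15-{(4R)-4-[(tert-butyldimethylsilyl)oxy]-2,6,6-trimethylcyclohex-1-en-1-yl}-6,13-dimethylpentadeca-2,6,8,10,12-pentaene-4,14-diynoic acid (carboxyl cis to the alkynyl group) | OC(=O)/C(Br)=C\C#C/C(C)=C/C=C/C=C/C=C(C)/C#CC1=C(C)C[C@@H](O[Si](C)(C)C(C)(C)C)CC1(C)C | intermediate
24 | (5Z)-3-bromo-5-[(2E,4E,6E,8E)-11-{(4R)-4-[(tert-butyldimethylsilyl)oxy]-2,6,6-trimethylcyclohex-1-en-1-yl}-2,9-dimethylundeca-2,4,6,8-tetraen-10-yn-1-ylidene]furan-2(5H)-one | CC1=C(C#C/C(C)=C/C=C/C=C/C=C(C)/C=C2C=C(Br)C(=O)O/2)C(C)(C)C[C@H](O[Si](C)(C)C(C)(C)C)C1 | intermediate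
25 | 3,3'-bis-O-(tert-butyldimethylsilyl)-(3S,5R,6S,3'R)-pyrrhoxanthinol | CC1=C(C#C/C(C)=C/C=C/C=C/C=C(C)/C=C2C=C(/C=C/[C@@]34O[C@]3(C)C[C@@H](O[Si](C)(C)C(C)(C)C)CC4(C)C)C(=O)O/2)C(C)(C)C[C@H](O[Si](C)(C)C(C)(C)C)C1 | intermediate
26 | (3S,5R,6S,3'R)-pyrrhoxanthinol | CC1=C(C#C/C(C)=C/C=C/C=C/C=C(C)/C=C2C=C(/C=C/[C@@]34O[C@]3(C)C[C@@H](O)CC4(C)C)C(=O)O/2)C(C)(C)C[C@H](O)C1 | target

**Step count**
- Total step count: 13.
- Longest linear sequence: 8 steps (steps 1, 2, 3, 4, 5, 6, 12, 13, starting from 1).

**The three steps most likely to fail**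

Step 11, the proposed new cascade, could fail in four ways: coupling at the α-bromide, a second coupling of 24, 6-endo closure to the pyranone, or oxidative dimerisation of 20. The fallback uses known chemistry, separates the C–C and C–O events and masks the acid. It sets out from 20 and comes back to the route at 24. Methyl propiolate is brominated (Br2, CCl4, 70 °C) to methyl (E)-2,3-dibromoacrylate F1. This undergoes the established β-selective Sonogashira coupling with 20 (Pd(PPh3)4, CuI, Et3N, MeCN, rt) to give the methyl ester of acid 23 F2. LiOH in THF–H2O frees acid 23, which is now isolated, and AgNO3 (10 mol %) in acetone closes it 5-exo-dig to 24. This costs two extra steps.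

Step 8, the twofold Wittig reaction on the glyoxal equivalent, carries three risks. The dialdehyde may be consumed by base, the reaction may stop at 18, or it may give E/Z mixtures. Such mixtures cannot be equilibrated afterwards, because the ethynyl-substituted trisubstituted double bonds would scramble as well. The fallback builds the tetraene one double bond at a time without any dialdehyde. It sets out from 12 (together with 14 from step 7) and comes back at 19. MnO2 in CH2Cl2 oxidises 12 to (E)-3-methylpent-2-en-4-ynal F3. Two-carbon homologation with the stabilised ylide Ph3P=CHCHO (toluene, 60 °C) gives dienynal 18 as an isolated all-E compound. A single Wittig reaction of 18 with ylide 16 (from 14 and NaOMe) then gives 19. This costs two extra steps.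

Step 3, the Stille hydroxymethylation, may suffer from slow transmetalation at the tetrasubstituted triflate next to the quaternary carbon, from butyl transfer or from reduction. The fallback replaces the tin reagent by carbon monoxide as the one-carbon source. It sets out from 4 and comes back at 6. Methoxycarbonylation (Pd(OAc)2, PPh3, CO 1 atm, MeOH, Et3N, DMF, 60 °C) gives methyl (R)-4-[(tert-butyldimethylsilyl)oxy]-2,6,6-trimethylcyclohex-1-ene-1-carboxylate F4. Reduction with i-Bu2AlH (CH2Cl2, −78 °C) then gives 6. This costs one extra step.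

**Further compounds**
F1 | step 11 | methyl (E)-2,3-dibromoacrylate | COC(=O)/C(Br)=C\Br
F2 | step 11 | methyl (2E,6E,8E,10E,12E)-2-bromo-15-{(4R)-4-[(tert-butyldimethylsilyl)oxy]-2,6,6-trimethylcyclohex-1-en-1-yl}-6,13-dimethylpentadeca-2,6,8,10,12-pentaene-4,14-diynoate (methyl ester of acid 23) | COC(=O)/C(Br)=C\C#C/C(C)=C/C=C/C=C/C=C(C)/C#CC1=C(C)C[C@@H](O[Si](C)(C)C(C)(C)C)CC1(C)C
F3 | step 8 | (E)-3-methylpent-2-en-4-ynal | C#C/C(C)=C/C=O
F4 | step 3 | methyl (R)-4-[(tert-butyldimethylsilyl)oxy]-2,6,6-trimethylcyclohex-1-ene-1-carboxylate | CC1=C(C(=O)OC)C(C)(C)C[C@H](O[Si](C)(C)C(C)(C)C)C1
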